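(The runs stem from a simulated flask with made-up constants, noise included.)

The pitfall in this run is to compare the flasks at equal times. At 6.0 h the alder run has made 2.15 times the G of the ash run, on 2.00 times the charge, and that looks like an order above one. But alder then holds more G, so the two flasks are not in the same state.

| flask | X | time |
|---|---|---|
| ash | 80.0 mM |  |
| alder | 160 mM |  |
| elm | 80.0 mM | 12 h |

- ash run (time / h: [G] / mM): 1.2: 10.63; 2.4: 23.74; 3.6: 35.67; 4.8: 45.77; 6.0: 54.02
- alder run (time / h: [G] / mM): 1.2: 22.54; 2.4: 50.59; 3.6: 77.04; 4.8: 98.51; 6.0: 115.96

(standard deviation of a reading: 0.2 mM)

- how the opening rate goes with [X] round the charge of the ash run: the exponent of the rate at two percent of X gone to G (one fixed amount of G, the same in the runs compared)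
- G in the elm run at 12 h, as a share of the X charged

- Overall: X -> G.
- Constant volume, constant temperature.
- An order is taken over about fifteen percent of the charge, up and down.

I work with the fraction not yet G, which is one minus G over the charge. The bench rule for a first-order run says equal intervals multiply this fraction by the same factor, so its log drop per hour stays constant. In the ash run the first interval gives 0.119 h⁻¹, and the last gives 0.230 h⁻¹. Their ratio of 1.93 breaks the rule at the opening, which is a lag (an induction period). The interval before the last gives 0.215 h⁻¹, a ratio of 1.07, so I take the rule as a fair guide to the ash run from 3.6 h on, though these readings still creep upward.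

I carry the late constant, the log drop per hour of the fraction not yet G over the last interval. Elm repeats the ash charge, so I start from the ash fraction of 0.325 at 6.0 h and run it on to 12 h, which gives me 91.8% G.

The forecast says 92% and an order of 0.85, noting that “alder reaches any given G sooner, so that comparison is confounded”.

The flask gives 92.9% and an order of 0.89.

    X ⇌ L (0.3074 h⁻¹, 0.1501 h⁻¹)
    L → G (0.3128 h⁻¹)
    X + G → 2 G (1.260 M⁻¹ h⁻¹)
    X → G (0.08244 h⁻¹)

From the ash fraction at 6.0 h to the elm share at 12 h, the log drop per hour reads 0.254 h⁻¹, above the late constant of 0.230 h⁻¹. The elm share stands this high because of the step X → G: the run without that step ends at 85.7%. Averaged over the full 12 h, the log drop per hour of that run is 0.162 h⁻¹, lower than the 0.221 h⁻¹ of the elm run as it is.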